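**Conventions and assumptions**

- Locants C1–C11 are those of the tricyclo[5.4.0.0^2,8]undecane skeleton of the target (cyclobutane C1–C2–C8–C7, ketone at C11). C13 is the carbon on C6 that ends as CH2OAc. "C8 face" and "C1 face" name the two faces of the seven-membered ring.
- Assumption on step 4: the rhodium/(S)-BINAP catalyst is taken to deliver the alkenyl group to the α-si face of the acyclic (E)-enone, as it does with cyclic enones; if the first batch shows the opposite sense, (R)-BINAP is used instead.
- The C6 configuration of 31, 33 and 34 is drawn as expected from alkylation anti to the C3 side chain; it is erased in step 20, so either epimer serves.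

## Analysis of the target

Compound 47 is a longipinane. Its cyclobutane C1–C2–C8–C7 is spanned on one side by the three-carbon bridge C9–C10–C11 (cyclohexanone) and on the other by the four-carbon bridge C3–C4–C5–C6 (cycloheptane). It has eight stereocentres. C1, C2, C7 and C8 are locked together by the cage, the C9 methyl lies on the side of C7, the C3 hydroxyl and the C13 arm on C6 lie on the C1 face, and the C5 angelate lies on the C8 face, trans to C13. Two stereocentres are quaternary (C2 in the cyclobutane, C6 beside it), and C6 is flanked by the C5 carbinol, so a fully substituted carbon and a neopentylic secondary ester must be set as a pair. The sensitive groups are the angelate (Z to E isomerisation), the primary acetate beside free or freed hydroxyls (acyl migration under base) and the cyclobutyl ketone, which rules out a β-dicarbonyl across C7/C11 at any stage. The oxygens at C3, C5 and C13 must end as three different functions, which costs protecting-group steps. The plan rests on the C5–C6 pair: C6 with its arm C13 is read as the α-carbon of an ester, C5 as the terminus of a (Z)-enol ether, and the C3 oxygen as the place where the ester oxygen was bound. C3–O–C13(=O)–C6 is then a seven-membered lactone bridging C2 and C7, and a [3,3] shift of its ketene acetal exchanges O and C13 in the ring for C4 and C5. The ring stays seven-membered, so this is a lactone-to-carbocycle transposition, not a change of ring size.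

## Retrosynthetic reasoning

**47 ⇒ 46 ⇒ 43 (+ 44).** The angelate C–O bond at C5 is cut last but one, so the isomerisable ester meets only the final unmasking. The C3 hydroxyl and the C11 ketone are kept masked in 46 as a silyl ether and a dioxolane that fall in one acidic step. The forward acylation has to work on a neopentylic alcohol without touching the angelate geometry.

**43 ⇒ 40.** The three hydroxyls are told apart by their order of appearance and their class: the primary one is acetylated, the C3 hydroxyl is silylated with the more robust silyl group, and the C5 oxygen, which already carries a labile silyl group, is freed last.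

**40 ⇒ 39 ⇒ 38.** The C3–O bond is cut back to a C3=C4 alkene. The C13 hydroxymethyl on the C1 face directs the epoxide to that face, and hydride opening at C4 leaves the C3 oxygen cis to C13. No carbon–carbon bond is involved and C3 is set from C6.

**38 ⇒ 37 ⇒ 34.** The C5–C6 bond is cut and the C3–O bond restored, which turns the cycloheptene acid 37 into the bridged lactone 34 with a (Z)-silyloxyvinyl group on C3. The cut is made here because it is the only one that creates the quaternary centre C6 and the C5 carbinol together, with chirality relayed from C3. The forward reaction must form the ketene acetal cleanly and pass through a boat array, the only one the bridged lactone allows.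

**34 ⇒ 33 ⇒ 31 ⇒ 29 ⇒ 27.** The enol ether comes from aldehyde 33, the aldehyde from the terminal alkene of 31, the C6 methyl from enolate alkylation of 29, and the lactone C13–O bond from hydroxy acid 27. The two arms are cis-1,3 on the cyclobutane and held close, which should make the seven-membered lactonisation easy.

**27 ⇒ 26 ⇒ 22 + 23.** The C3–C4 bond is cut to the neopentylic aldehyde 22 and the allyl nucleophile 23. The forward addition must set C3 by reagent control, because C3 decides which face of the ketene acetal is attacked later.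

**22 ⇒ 19 ⇒ 18 ⇒ 16 ⇒ 15 + 10.** The C6–C7 bond is cut as an olefination of the cyclobutanone 15 followed by hydrogenation from the face away from the C2 arm, which places the acetate arm cis to C3. The C11 ketone is carried as a methylidene until C7 is no longer a ketone.

**15 ⇒ 12.** The cyclobutane bonds C7–C8 and C1–C2 are cut together as an intramolecular vinylketene–alkene cycloaddition. The (E)-alkene geometry gives the C2 configuration, and the C9 methyl selects the face.

**12 ⇒ 11 ⇒ 9 + 10; 9 ⇒ 7 + 8; 7 ⇒ 1.** The acid is opened to ketone 9 and the phosphonate 10. C9 is set by a catalytic asymmetric conjugate addition of alkenylboronic acid 7 to enone 8, and 7 comes from propargyl alcohol 1 by syn-carbometalation, which fixes the alkene geometry.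

## Alternatives that were turned down

**Alternative 1:** The cyclobutane bond C2–C8 is cut, leading to the cis-fused bicyclo[5.4.0]undecane A1 with a C2–C3 epoxide and a silyl dienol ether of the C11 ketone. In the forward step Me2AlCl activates the epoxide and C8, the γ-carbon of the dienol ether, attacks C2 with inversion. The product A2 would then hold the cyclobutane, both bridged rings, quaternary C2 and a free C3 hydroxyl, with the C9 methyl left for a conjugate addition.
- For: it makes two rings and two stereocentres in one step, and it needs no protecting group on O3. On both points it is stronger than the chosen plan, which spends five steps on the C3 hydroxyl.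
- Against: it is a 4-exo closure onto a tertiary epoxide carbon. Under a Lewis acid the cationic character at C2 offers cheaper exits (hydride or alkyl shift to a ketone or ring-contracted aldehyde, elimination to an allylic alcohol). The dienol ether can also react at C10. A1 must already contain the C5/C6 pair and the ring-fusion centres in a flexible seven-membered ring.
- Comparison: the chosen route makes the cyclobutane early by a cycloaddition known for bicyclo[3.1.1]heptanones and puts its risk in a thermally allowed shift with a forced geometry.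

**Alternative 2:** The C3–C4 bond is cut, leading to the bicyclo[3.1.1]heptane A3 with a 1,3-dithian-2-yl group on C2 and a C7 side chain ending in C4H2Cl. In the forward step n-BuLi forms the 2-lithiodithiane, which displaces the chloride to give A4 with C3 as a masked ketone.
- For: dithiane alkylation of a primary halide is at least as dependable as anything in the chosen route, and the C3 ketone allows a late reduction.
- Against: the dithiane sits on a quaternary cyclobutane carbon, so the anion is slow to form and to alkylate. The chloride is β to the C5 ether, so elimination competes with a seven-membered closure. Above all, A3 needs the C5 carbinol and the C6 quaternary centre set on an open chain with no ring to control them.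
- Comparison: the step count would be similar, but the hardest stereochemical problem is left unsolved, whereas the sigmatropic step solves it by relay from C3.

**Alternative 3:** The cyclobutane bond C1–C7 is cut through a 1,2-shift, leading to the longibornane-type hydroxy mesylate A5, a norbornane with the tertiary hydroxyl on C11 and the mesylate on C1. In the forward step Et3Al ionises the mesylate while C7 migrates from C11 to C1 and C11 becomes the ketone, giving A6.
- For: the shift is stereospecific and delivers cyclobutane, C11 ketone and a fully substituted seven-membered ring at once. In events per step it is the strongest of the four plans.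
- Against: it runs from a norbornane to a markedly more strained bicyclo[3.1.1]heptane, against the usual direction of such shifts. It needs an endo mesylate antiperiplanar to C11–C7, while migration of C10 competes. The neopentylic mesylate beside quaternary C2 invites shifts from C2. A5 is itself a tricycle with nine stereocentres that needs a long synthesis.
- Comparison: the chosen plan reaches its precursor by standard reactions and keeps the cyclobutane intact once formed.

Key step: step 20

## Route

Step 1
Reactants: 1 propargyl alcohol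
Product: 3 (E)-3-iodo-2-methylprop-2-en-1-ol, via alkenylalane 2 (not isolated)
Conditions: Me3Al, (C5H5)2ZrCl2 (0.25 equiv), CH2Cl2, 0 °C → rt; then I2, THF, −30 → 0 °C
Reagents that add atoms: trimethylaluminium C[Al](C)C; iodine II
Why: Zirconium-catalysed carboalumination (Negishi) adds methyl and aluminium syn across the alkyne with aluminium at the terminus, and iodinolysis with retention gives the (E)-iodide; this geometry later becomes the configuration of quaternary C2.

Step 2
Reactants: 3 (E)-3-iodo-2-methylprop-2-en-1-ol
Product: 4 (E)-tert-butyl[(3-iodo-2-methylprop-2-enyl)oxy]diphenylsilane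
Conditions: t-BuPh2SiCl, imidazole, DMF, rt
Reagents that add atoms: tert-butyl(chloro)diphenylsilane CC(C)(C)[Si](Cl)(c1ccccc1)c1ccccc1
Why: Standard silylation of a primary alcohol; the tert-butyldiphenylsilyl ether is chosen because it should survive organolithium, hydroxide, hot amine and mild Lewis acid in steps 3 to 11.

Step 3
Reactants: 4 (E)-tert-butyl[(3-iodo-2-methylprop-2-enyl)oxy]diphenylsilane
Product: 7 (E)-[3-(tert-butyldiphenylsilyloxy)-2-methylprop-1-enyl]boronic acid, via alkenyllithium 5 (not isolated), via diisopropyl alkenylboronate 6 (not isolated)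
Conditions: t-BuLi (2.1 equiv), Et2O, −78 °C; B(Oi-Pr)3, −78 °C → rt; 1 M HCl, 0 °C
Reagents that add atoms: triisopropyl borate CC(C)OB(OC(C)C)OC(C)C; water O
Why: Iodine–lithium exchange and borate trapping both proceed with retention at the alkenyl carbon; lithium is trans to the silyloxymethyl group, so no 1,4-silyl shift is possible.

Step 4
Reactants: 7 (E)-[3-(tert-butyldiphenylsilyloxy)-2-methylprop-1-enyl]boronic acid; 8 (E)-pent-3-en-2-one
Product: 9 (4R,5E)-7-(tert-butyldiphenylsilyloxy)-4,6-dimethylhept-5-en-2-one
Conditions: [Rh(OH)((S)-BINAP)]2 (3 mol%), dioxane/H2O (10:1), 35 °C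
Reagents that add atoms: none
Why: Rhodium-catalysed asymmetric conjugate addition of an alkenylboronic acid to an enone (Hayashi–Miyaura reaction); the chiral rhodium–alkenyl species adds to one enantioface and sets C9 as R by catalyst control, with the alkene geometry of 7 retained.

Step 5
Reactants: 9 (4R,5E)-7-(tert-butyldiphenylsilyloxy)-4,6-dimethylhept-5-en-2-one; 10 triethyl phosphonoacetate
Product: 11 ethyl (2E,5R,6E)-8-(tert-butyldiphenylsilyloxy)-3,5,7-trimethylocta-2,6-dienoate
Conditions: NaH, THF, 0 → 60 °C; chromatography removes the 2Z isomer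
Reagents that add atoms: none
Why: Horner–Wadsworth–Emmons olefination of a methyl ketone should favour the 2E ester, which places the methyl group cis to the carbonyl as step 7 requires.

Step 6
Reactants: 11 ethyl (2E,5R,6E)-8-(tert-butyldiphenylsilyloxy)-3,5,7-trimethylocta-2,6-dienoate
Product: 12 (2E,5R,6E)-8-(tert-butyldiphenylsilyloxy)-3,5,7-trimethylocta-2,6-dienoic acid
Conditions: LiOH·H2O, THF/MeOH/H2O, 45 °C; then 1 M HCl to pH 3
Reagents that add atoms: lithium hydroxide [Li+].[OH-]
Why: Saponification; the hindered silyl ether and both alkenes should be inert to aqueous hydroxide at this temperature.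

Step 7
Reactants: 12 (2E,5R,6E)-8-(tert-butyldiphenylsilyloxy)-3,5,7-trimethylocta-2,6-dienoic acid
Product: 15 7-[(tert-butyldiphenylsilyloxy)methyl]-4,7-dimethyl-2-methylidenebicyclo[3.1.1]heptan-6-one (7-methyl syn to the C2–C4 bridge; 4-methyl on the side of the carbonyl bridge), via acid chloride 13 (not isolated), via vinylketene 14 (not isolated)
Conditions: 1-chloro-N,N,2-trimethylprop-1-en-1-amine, CH2Cl2, 0 °C → rt; then slow addition to Et3N, toluene, 110 °C (high dilution)
Reagents that add atoms: none
Why: Triethylamine removes a proton from the methyl group cis to the acyl chloride to give the vinylketene, which undergoes intramolecular ketene–alkene [2+2] cycloaddition, the ketene carbonyl carbon bonding to the less substituted alkene carbon (C8) and the ketene α-carbon to C2. The addition is suprafacial on the alkene, so the (E) geometry puts the C2 methyl on the side of the three-carbon bridge, and the C9 methyl takes the position anti to C2 to avoid allylic strain with that methyl, which selects the face and sets C1, C2 and C8.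

Step 8
Reactants: 15 bicyclic methylidene ketone; 10 triethyl phosphonoacetate
Product: 16 ethyl 2-{7-[(tert-butyldiphenylsilyloxy)methyl]-4,7-dimethyl-2-methylidenebicyclo[3.1.1]heptan-6-ylidene}acetate (C6=C7 geometric isomers)
Conditions: NaH, DME, 0 → 80 °C
Reagents that add atoms: none
Why: Horner–Wadsworth–Emmons olefination of a strained cyclobutanone, which is not enolisable at its bridgeheads; both alkene isomers converge in step 10.

Step 9
Reactants: 16 exocyclic enoate with C11 methylidene
Product: 18 ethyl 2-{7-[(tert-butyldiphenylsilyloxy)methyl]-4,7-dimethyl-2-oxobicyclo[3.1.1]heptan-6-ylidene}acetate, via vicinal diol 17 (not isolated)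
Conditions: OsO4 (2 mol%), NaIO4 (4 equiv), 2,6-lutidine, dioxane/H2O (3:1), rt
Reagents that add atoms: osmium tetroxide O=[Os](=O)(=O)=O; sodium periodate [Na+].[O-]I(=O)(=O)=O
Why: Lemieux–Johnson cleavage; osmylation should take the electron-rich 1,1-disubstituted alkene much faster than the hindered conjugated enoate, and C7 is no longer a ketone, so no β-diketone arises.

Step 10
Reactants: 18 keto enoate
Product: 19 ethyl 2-{7-[(tert-butyldiphenylsilyloxy)methyl]-4,7-dimethyl-2-oxobicyclo[3.1.1]heptan-6-yl}acetate (acetate arm cis to the silyloxymethyl arm across the cyclobutane)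
Conditions: H2 (1 atm), 10% Pd/C, EtOAc, rt
Reagents that add atoms: none
Why: Heterogeneous hydrogenation; the silyloxymethyl group on C2 points straight at one face of the exocyclic alkene, so hydrogen should add from the side of the three-carbon bridge and leave the C6 arm syn to the C3 arm, setting C7.

Step 11
Reactants: 19 keto ester
Product: 20 the C11 ethylene ketal of 19
Conditions: Me3SiOCH2CH2OSiMe3, Me3SiOTf (5 mol%), CH2Cl2, −78 → −20 °C
Reagents that add atoms: 1,2-bis(trimethylsilyloxy)ethane C[Si](C)(C)OCCO[Si](C)(C)C
Why: Noyori ketalisation under aprotic conditions protects C11 against the organometallic and hydride steps without touching the ester or the silyl ether.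

Step 12
Reactants: 20 ketal ester silyl ether
Product: 21 primary alcohol at C3
Conditions: Bu4NF, AcOH (1:1), THF, rt → 40 °C
Reagents that add atoms: none
Why: Fluoride cleavage of the silyl ether; buffering with acetic acid keeps the alkoxide from attacking the neighbouring ester.

Step 13
Reactants: 21 primary alcohol
Product: 22 aldehyde at C3
Conditions: Dess–Martin periodinane, NaHCO3, CH2Cl2, 0 °C → rt
Reagents that add atoms: none
Why: Dess–Martin oxidation; the aldehyde is attached to quaternary C2 and cannot enolise.

Step 14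
Reactants: 22 aldehyde; 23 allylmagnesium bromide
Product: 26 (R)-homoallylic alcohol at C3, via (+)-B-allyldiisopinocampheylborane 24 (not isolated), via dialkylborinate 25 (not isolated)
Conditions: (+)-B-methoxydiisopinocampheylborane + 23, Et2O, 0 °C → rt; then 22, −78 °C; then 30% H2O2, pH 7 phosphate buffer, MeOH, 0 °C → rt
Reagents that add atoms: none
Why: Brown allylboration through a closed chair transition state; the reagent derived from (−)-α-pinene should add to the re face and set C3 as R by reagent control, since the neopentylic aldehyde has little bias of its own.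

Step 15
Reactants: 26 hydroxy ester
Product: 27 hydroxy acid
Conditions: LiOH·H2O, THF/H2O, rt; then 1 M HCl to pH 4, 0 °C
Reagents that add atoms: lithium hydroxide [Li+].[OH-]
Why: Saponification of an unhindered ester; the dioxolane tolerates the brief, cold acidification.

Step 16
Reactants: 27 hydroxy acid
Product: 29 seven-membered lactone bridging C2 and C7 (allyl on C3), via mixed anhydride 28 (not isolated)
Conditions: 2,4,6-Cl3C6H2COCl, Et3N, THF, rt; then slow addition to DMAP, toluene, 80 °C (high dilution)
Reagents that add atoms: none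
Why: Yamaguchi lactonisation; the acid and alcohol arms are cis-1,3 on the cyclobutane and point toward each other, and acyl activation leaves the C3 configuration untouched.

Step 17
Reactants: 29 lactone
Product: 31 α-methyl lactone, via lithium enolate 30 (not isolated)
Conditions: LiN(i-Pr)2, THF, −78 °C; MeI, −78 → −40 °C
Reagents that add atoms: iodomethane CI
Why: Enolate alkylation; the methyl group should enter anti to the C3 allyl group, but the C6 configuration is removed again in step 20.

Step 18
Reactants: 31 α-methyl lactone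
Product: 33 β-acyloxy aldehyde (C5 aldehyde), via secondary ozonide 32 (not isolated)
Conditions: O3, CH2Cl2, −78 °C; then PPh3, −78 °C → rt
Reagents that add atoms: ozone [O-][O+]=O
Why: Ozonolysis with reductive work-up cleaves the only alkene and leaves C4 and C5 as the two-carbon unit needed for the enol ether.

Step 19
Reactants: 33 aldehyde
Product: 34 bridging lactone with (Z)-2-(triethylsilyloxy)vinyl group on C3
Conditions: Et3SiOTf, Et3N, CH2Cl2, −78 → −20 °C
Reagents that add atoms: triethylsilyl trifluoromethanesulfonate CC[Si](CC)(CC)OS(=O)(=O)C(F)(F)F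
Why: Soft enolisation: O-silylation gives a silyloxocarbenium ion whose deprotonation should favour the (Z)-enol ether, and the low temperature and the absence of a free enolate are meant to suppress β-elimination of the lactone carboxylate.

Step 20
Reactants: 34 bridging lactone with (Z)-silyl enol ether
Product: 37 tricyclic cycloheptene C13 carboxylic acid (C5 triethylsilyl ether), via silyl ketene acetal 35 (not isolated), via trimethylsilyl ester 36 (not isolated)
Conditions: LiN(i-Pr)2, Me3SiCl/Et3N, THF, −78 °C; then toluene, 100 °C; then aqueous citric acid, rt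
Reagents that add atoms: none
Why: The amide base removes the C6 proton in the presence of Me3SiCl, so the lactone enolate is trapped at oxygen as ketene acetal 35, whose C6=C13 geometry is fixed by the ring. Heating then drives a concerted, suprafacial [3,3] sigmatropic shift, an Ireland–Claisen rearrangement in its lactone variant with an alkenyl group on the carbinol carbon, in which C3–O breaks as C5–C6 forms; hydrolysis of silyl ester 36 gives 37. The carbocyclic seven-membered ring C1–C7 is closed by this pericyclic C5–C6 bond formation: O and C13 leave the ring and C4 and C5 enter it, so a seven-membered lactone becomes a seven-membered carbocycle with a C3=C4 alkene. C6 and C3, the 1,4-termini of the six-atom array, are tied by the three-atom bridge through C7, C1 or C8, and C2, so only the boat arrangement is possible. Quaternary C6 is controlled by the C3 configuration: the side chain lies on the C8 face of the lactone, C5 bonds to that face of the ketene acetal, and C13 is left on the C1 face. C5 is controlled by the (Z)-enol ether geometry, which in the boat places the silyloxy group on the tether side and gives the C5–O bond anti to C13. The step needs complete O-silylation and an intact enol ether, which the in situ quench and the neutral thermal conditions should secure.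

Step 21
Reactants: 37 carboxylic acid
Product: 38 primary alcohol at C13
Conditions: LiAlH4, THF, 0 → 65 °C
Reagents that add atoms: none
Why: Hydride reduction of a hindered acid; the ketal, the silyl ether and the isolated alkene are inert.

Step 22
Reactants: 38 bishomoallylic alcohol
Product: 39 C3–C4 epoxide on the C1 face
Conditions: VO(acac)2 (5 mol%), t-BuOOH, CH2Cl2, 0 °C → rt
Reagents that add atoms: tert-butyl hydroperoxide CC(C)(C)OO
Why: Vanadium-catalysed hydroxyl-directed epoxidation delivers oxygen from the face of the C13 hydroxymethyl group, while the C5 silyloxy group shields the other face; the hydroxyl is cis to the epoxide and cannot open it from the rear.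

Step 23
Reactants: 39 epoxy alcohol
Product: 40 diol (C3–OH and C13–OH; C5 triethylsilyl ether)
Conditions: LiEt3BH, THF, 0 → 50 °C
Reagents that add atoms: none
Why: SN2 opening of the epoxide by hydride at C4, because C3 is neopentylic (next to quaternary C2); the C3–O bond is untouched, so the hydroxyl stays on the C1 face.

Step 24
Reactants: 40 diol
Product: 41 C13 acetate
Conditions: Ac2O (1.2 equiv), pyridine, CH2Cl2, 0 °C
Reagents that add atoms: acetic anhydride CC(=O)OC(C)=O
Why: The primary hydroxyl should acylate far faster than the neopentylic secondary one at C3 without a nucleophilic catalyst.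

Step 25
Reactants: 41 hydroxy acetate
Product: 42 C3 tert-butyldimethylsilyl ether
Conditions: t-BuMe2SiOTf, 2,6-lutidine, CH2Cl2, −78 → 0 °C
Reagents that add atoms: tert-butyldimethylsilyl trifluoromethanesulfonate CC(C)(C)[Si](C)(C)OS(=O)(=O)C(F)(F)F
Why: A silyl triflate is reactive enough for the hindered C3 hydroxyl; the new ether is more robust than the triethylsilyl ether at C5, which allows step 26.

Step 26
Reactants: 42 bis-silyl ether
Product: 43 C5 alcohol
Conditions: HF·pyridine, pyridine, THF, 0 °C
Reagents that add atoms: none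
Why: Buffered fluoride removes the triethylsilyl ether selectively; the medium is not basic, so the acetate should not migrate.

Step 27
Reactants: 43 C5 alcohol; 44 angelic acid
Product: 46 C5 angelate, via angelic 2,4,6-trichlorobenzoic anhydride 45 (not isolated)
Conditions: 44, 2,4,6-Cl3C6H2COCl, Et3N, toluene, rt; then 43, 80 °C
Reagents that add atoms: none
Why: Acylation through the Yamaguchi mixed anhydride, in which the alcohol attacks the unhindered angeloyl carbonyl; omitting DMAP is meant to avoid Z to E isomerisation of the angeloyl group.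

Step 28
Reactants: 46 protected angelate
Product: 47 CNP0212099.1
Conditions: 48% aq. HF, MeCN, 0 °C → rt
Reagents that add atoms: water O
Why: Aqueous acidic fluoride cleaves the C3 silyl ether and hydrolyses the dioxolane to the C11 ketone in one operation, under which both esters and the angelate geometry should survive.

## Compound list

1 | propargyl alcohol | C#CCO | starting material
2 | (E)-alkenylalane from carboalumination of 1 | C[Al](C)OC/C(C)=C/[Al](C)C | intermediate
3 | (E)-3-iodo-2-methylprop-2-en-1-ol | OC/C(C)=C/I | intermediate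
4 | (E)-tert-butyl[(3-iodo-2-methylprop-2-enyl)oxy]diphenylsilane | CC(C)(C)[Si](c1ccccc1)(c1ccccc1)OC/C(C)=C/I | intermediate
5 | (E)-[3-(tert-butyldiphenylsilyloxy)-2-methylprop-1-enyl]lithium | [Li]/C=C(C)/CO[Si](c1ccccc1)(c1ccccc1)C(C)(C)C | intermediate
6 | diisopropyl (E)-[3-(tert-butyldiphenylsilyloxy)-2-methylprop-1-enyl]boronate | CC(C)OB(OC(C)C)/C=C(C)/CO[Si](c1ccccc1)(c1ccccc1)C(C)(C)C | intermediate
7 | (E)-[3-(tert-butyldiphenylsilyloxy)-2-methylprop-1-enyl]boronic acid | OB(O)/C=C(C)/CO[Si](c1ccccc1)(c1ccccc1)C(C)(C)C | intermediate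
8 | (E)-pent-3-en-2-one | C/C=C/C(C)=O | starting material
9 | (4R,5E)-7-(tert-butyldiphenylsilyloxy)-4,6-dimethylhept-5-en-2-one | CC(=O)C[C@@H](C)/C=C(\C)CO[Si](c1ccccc1)(c1ccccc1)C(C)(C)C | intermediate
10 | triethyl phosphonoacetate | CCOC(=O)CP(=O)(OCC)OCC | starting material
11 | ethyl (2E,5R,6E)-8-(tert-butyldiphenylsilyloxy)-3,5,7-trimethylocta-2,6-dienoate | CCOC(=O)/C=C(\C)C[C@@H](C)/C=C(\C)CO[Si](c1ccccc1)(c1ccccc1)C(C)(C)C | intermediate
12 | (2E,5R,6E)-8-(tert-butyldiphenylsilyloxy)-3,5,7-trimethylocta-2,6-dienoic acid | OC(=O)/C=C(\C)C[C@@H](C)/C=C(\C)CO[Si](c1ccccc1)(c1ccccc1)C(C)(C)C | intermediate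
13 | acid chloride of 12 | ClC(=O)/C=C(\C)C[C@@H](C)/C=C(\C)CO[Si](c1ccccc1)(c1ccccc1)C(C)(C)C | intermediate
14 | vinylketene from 13 (C11 methylidene) | O=C=CC(=C)C[C@@H](C)/C=C(\C)CO[Si](c1ccccc1)(c1ccccc1)C(C)(C)C | intermediate
15 | 7-[(tert-butyldiphenylsilyloxy)methyl]-4,7-dimethyl-2-methylidenebicyclo[3.1.1]heptan-6-one (7-methyl syn to the C2–C4 bridge, 4-methyl on the side of the carbonyl bridge) | O=C1[C@H]2C(=C)C[C@@H](C)[C@@H]1[C@@]2(C)CO[Si](c3ccccc3)(c3ccccc3)C(C)(C)C | intermediate
16 | ethyl 2-(bicyclo[3.1.1]heptan-6-ylidene)acetate from 15 (C11 methylidene; C6=C7 isomer mixture) | CCOC(=O)C=C1[C@H]2C(=C)C[C@@H](C)[C@@H]1[C@@]2(C)CO[Si](c3ccccc3)(c3ccccc3)C(C)(C)C | intermediate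
17 | C11 vicinal diol from osmylation of 16 (C11 configuration not defined) | CCOC(=O)C=C1[C@H]2C(O)(CO)C[C@@H](C)[C@@H]1[C@@]2(C)CO[Si](c3ccccc3)(c3ccccc3)C(C)(C)C | intermediate
18 | C11 ketone with exocyclic enoate (C6=C7 isomer mixture) | CCOC(=O)C=C1[C@H]2C(=O)C[C@@H](C)[C@@H]1[C@@]2(C)CO[Si](c3ccccc3)(c3ccccc3)C(C)(C)C | intermediate
19 | keto ester with the acetate arm on C7 cis to the C2 silyloxymethyl arm | CCOC(=O)C[C@@H]1[C@H]2C(=O)C[C@@H](C)[C@@H]1[C@@]2(C)CO[Si](c3ccccc3)(c3ccccc3)C(C)(C)C | intermediate
20 | C11 ethylene ketal of 19 | CCOC(=O)C[C@@H]1[C@H]2C3(OCCO3)C[C@@H](C)[C@@H]1[C@@]2(C)CO[Si](c4ccccc4)(c4ccccc4)C(C)(C)C | intermediate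
21 | C3 primary alcohol | CCOC(=O)C[C@@H]1[C@H]2C3(OCCO3)C[C@@H](C)[C@@H]1[C@@]2(C)CO | intermediate
22 | C3 aldehyde | CCOC(=O)C[C@@H]1[C@H]2C3(OCCO3)C[C@@H](C)[C@@H]1[C@@]2(C)C=O | intermediate
23 | allylmagnesium bromide | C=CC[Mg]Br | starting material
24 | (+)-B-allyldiisopinocampheylborane | C=CCB([C@H]1C[C@H]2C[C@@H]([C@@H]1C)C2(C)C)[C@H]1C[C@H]2C[C@@H]([C@@H]1C)C2(C)C | intermediate
25 | diisopinocampheylborinate of 26 | CCOC(=O)C[C@@H]1[C@H]2C3(OCCO3)C[C@@H](C)[C@@H]1[C@@]2(C)[C@@H](CC=C)OB([C@H]1C[C@H]2C[C@@H]([C@@H]1C)C2(C)C)[C@H]1C[C@H]2C[C@@H]([C@@H]1C)C2(C)C | intermediate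
26 | (3R)-homoallylic alcohol ester | CCOC(=O)C[C@@H]1[C@H]2C3(OCCO3)C[C@@H](C)[C@@H]1[C@@]2(C)[C@H](O)CC=C | intermediate
27 | hydroxy acid | OC(=O)C[C@@H]1[C@H]2C3(OCCO3)C[C@@H](C)[C@@H]1[C@@]2(C)[C@H](O)CC=C | intermediate
28 | mixed 2,4,6-trichlorobenzoic anhydride of 27 | O=C(OC(=O)C[C@@H]1[C@H]2C3(OCCO3)C[C@@H](C)[C@@H]1[C@@]2(C)[C@H](O)CC=C)c1c(Cl)cc(Cl)cc1Cl | intermediate
29 | seven-membered lactone (C13–O–C3) with allyl on C3 | O=C1C[C@@H]2[C@H]3C4(OCCO4)C[C@@H](C)[C@@H]2[C@@]3(C)[C@@H](CC=C)O1 | intermediate
30 | lithium enolate of 29 | [Li]OC1=C[C@@H]2[C@H]3C4(OCCO4)C[C@@H](C)[C@@H]2[C@@]3(C)[C@@H](CC=C)O1 | intermediate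
31 | α-methyl lactone (C6 methyl anti to the C3 allyl group) | O=C1[C@H](C)[C@@H]2[C@H]3C4(OCCO4)C[C@@H](C)[C@@H]2[C@@]3(C)[C@@H](CC=C)O1 | intermediate
32 | secondary ozonide of 31 (acetal carbon not defined) | O=C1[C@H](C)[C@@H]2[C@H]3C4(OCCO4)C[C@@H](C)[C@@H]2[C@@]3(C)[C@@H](CC5OCOO5)O1 | intermediate
33 | lactone aldehyde (C5 aldehyde) | O=C1[C@H](C)[C@@H]2[C@H]3C4(OCCO4)C[C@@H](C)[C@@H]2[C@@]3(C)[C@@H](CC=O)O1 | intermediate
34 | bridging lactone with (Z)-2-(triethylsilyloxy)vinyl on C3 | O=C1[C@H](C)[C@@H]2[C@H]3C4(OCCO4)C[C@@H](C)[C@@H]2[C@@]3(C)[C@@H](/C=C\O[Si](CC)(CC)CC)O1 | intermediate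
35 | trimethylsilyl ketene acetal of 34 | C[Si](C)(C)OC1=C(C)[C@@H]2[C@H]3C4(OCCO4)C[C@@H](C)[C@@H]2[C@@]3(C)[C@@H](/C=C\O[Si](CC)(CC)CC)O1 | intermediate
36 | trimethylsilyl ester of 37 | CC[Si](CC)(CC)O[C@@H]1C=C[C@]2(C)[C@@H]3[C@@H]([C@H]2C4(OCCO4)C[C@H]3C)[C@@]1(C)C(=O)O[Si](C)(C)C | intermediate
37 | tricyclic cycloheptene C13 carboxylic acid (C5–OSiEt3 on the C8 face, C13 on the C1 face) | CC[Si](CC)(CC)O[C@@H]1C=C[C@]2(C)[C@@H]3[C@@H]([C@H]2C4(OCCO4)C[C@H]3C)[C@@]1(C)C(=O)O | intermediate
38 | C13 primary alcohol | CC[Si](CC)(CC)O[C@@H]1C=C[C@]2(C)[C@@H]3[C@@H]([C@H]2C4(OCCO4)C[C@H]3C)[C@@]1(C)CO | intermediate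
39 | C3–C4 epoxide cis to the C13 hydroxymethyl group | CC[Si](CC)(CC)O[C@@H]1[C@H]5O[C@H]5[C@]2(C)[C@@H]3[C@@H]([C@H]2C4(OCCO4)C[C@H]3C)[C@@]1(C)CO | intermediate
40 | C3,C13 diol with C5 triethylsilyl ether | CC[Si](CC)(CC)O[C@@H]1C[C@@H](O)[C@]2(C)[C@@H]3[C@@H]([C@H]2C4(OCCO4)C[C@H]3C)[C@@]1(C)CO | intermediate
41 | C13 acetate | CC[Si](CC)(CC)O[C@@H]1C[C@@H](O)[C@]2(C)[C@@H]3[C@@H]([C@H]2C4(OCCO4)C[C@H]3C)[C@@]1(C)COC(C)=O | intermediate
42 | C3 tert-butyldimethylsilyl ether | CC[Si](CC)(CC)O[C@@H]1C[C@@H](O[Si](C)(C)C(C)(C)C)[C@]2(C)[C@@H]3[C@@H]([C@H]2C4(OCCO4)C[C@H]3C)[C@@]1(C)COC(C)=O | intermediate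
43 | C5 alcohol | O[C@@H]1C[C@@H](O[Si](C)(C)C(C)(C)C)[C@]2(C)[C@@H]3[C@@H]([C@H]2C4(OCCO4)C[C@H]3C)[C@@]1(C)COC(C)=O | intermediate
44 | angelic acid | C/C=C(/C)C(=O)O | starting material
45 | angelic 2,4,6-trichlorobenzoic anhydride | C/C=C(/C)C(=O)OC(=O)c1c(Cl)cc(Cl)cc1Cl | intermediate
46 | C5 angelate with C3 silyl ether and C11 ketal | C/C=C(/C)C(=O)O[C@@H]1C[C@@H](O[Si](C)(C)C(C)(C)C)[C@]2(C)[C@@H]3[C@@H]([C@H]2C4(OCCO4)C[C@H]3C)[C@@]1(C)COC(C)=O | intermediate
47 | CNP0212099.1 | C/C=C(/C)C(=O)O[C@@H]1C[C@@H](O)[C@]2(C)[C@@H]3[C@@H]([C@H]2C(=O)C[C@H]3C)[C@@]1(C)COC(C)=O | target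

## Step count and least certain steps

Total: 28 steps. Longest linear sequence: 28 steps (1 → 47); 19 steps lead to the rearrangement substrate 34.

**Step 20 (key step).** The boat transition state is strained, so the ketene acetal may be lost by reversion to the lactone, by C-silylation or by ionisation of the allylic C3–O bond before it rearranges. The fallback forms the same C5–C6 bond by a polar closure and never breaks the C3–O bond. It sets out from 31 and comes back at 40. Deprotonation of 31 and bromination with CBr4 should give the α-bromo lactone F1, and ozonolysis with Me2S work-up the bromo aldehyde F2. SmI2 in THF at −78 °C then effects an intramolecular Reformatsky reaction to the bridged β-hydroxy lactone F3. The chelated samarium enolate is expected to place the C5 hydroxyl syn to the lactone carbonyl, which is the wrong epimer. It is corrected by Dess–Martin oxidation to the β-keto lactone F4 and NaBH4 reduction from the open lactone side to the C5 alcohol F5. Silylation with Et3SiOTf gives the silyl ether F6, and LiAlH4 opens the lactone to 40.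

**Step 19.** Two processes threaten it: β-elimination of the lactone carboxylate from the β-acyloxy aldehyde under the amine, and incomplete Z selectivity in the deprotonation, which would pass on as the C5 epimer. The fallback makes C5 independent of the enol ether geometry. It sets out from 38 carried forward together with its C5 epimer F7 and comes back at 38. HF·pyridine gives the allylic diols F8, and MnO2 oxidises the allylic hydroxyl to the β-hydroxy enone F9. Me4NBH(OAc)3 delivers hydride from the side of the C13 hydroxyl and should give the 1,3-anti diol F10. Et3SiOTf gives the bis-silyl ether F11, and PPTS in MeOH removes the primary silyl group to return 38.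

**Step 23.** Hydride may enter at C3 instead of C4, because the C5 silyloxy group lies on the face from which C4 must be attacked. The fallback uses intramolecular delivery. It sets out from 39 and comes back at 43. HF·pyridine gives the epoxy diol F12, in which the C5 alkoxide is trans to the epoxide. NaAlH2(OCH2CH2OMe)2 then delivers hydride to the adjacent C4 and gives the triol F13. 2,2-Dimethoxypropane with PPTS ties O5 and O13 into the acetonide F14, t-BuMe2SiOTf silylates O3 to give F15, and aqueous acetic acid frees the diol F16. Selective acetylation of the primary hydroxyl gives 43.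

**Step 7.** The vinylketene may oligomerise, the base may deprotonate toward C10 instead of the methyl group, and the C9 methyl may give too little facial bias. The fallback uses the more electrophilic keteniminium ion. It sets out from 13 and comes back at 15. Treating 13 with Et3N and then pyrrolidine should give the deconjugated amide F17. Triflic anhydride and 2,4,6-collidine in 1,2-dichloroethane at 80 °C convert it by way of the keteniminium triflate F18 into the bicyclic iminium triflate F19, which aqueous NaHCO3 hydrolyses to 15.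

**Step 14.** Facial control may be poor if the bias of the cage opposes the reagent. The fallback sets C3 by reduction. It sets out from 22 and comes back at 26. Direct addition of 23 gives the C3-epimeric alcohols F20, buffered Dess–Martin oxidation gives the allyl ketone F21, and reduction with the (S)-methyl oxazaborolidine catalyst and catecholborane at −78 °C should give 26, the quaternary C2 acting as the large group.

**Step 27.** Acylation of the neopentylic C5 hydroxyl may be slow, which gives time for Z to E isomerisation of the angeloyl unit or for acetyl migration from O13. The fallback builds the double bond on the ester. It sets out from 43 and comes back at 46. Esterification with 2-[bis(2,2,2-trifluoroethoxy)phosphoryl]propanoic acid and dicyclohexylcarbodiimide gives the phosphonate ester F22, and Still–Gennari olefination with acetaldehyde (KN(SiMe3)2, 18-crown-6, THF, −78 °C) should give the (Z)-ester 46.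

## Further compounds

F1 | step 20 | α-bromo-α-methyl lactone from 31 | O=C1[C@](C)(Br)[C@@H]2[C@H]3C4(OCCO4)C[C@@H](C)[C@@H]2[C@@]3(C)[C@@H](CC=C)O1
F2 | step 20 | bromo lactone aldehyde | O=C1[C@](C)(Br)[C@@H]2[C@H]3C4(OCCO4)C[C@@H](C)[C@@H]2[C@@]3(C)[C@@H](CC=O)O1
F3 | step 20 | bridged β-hydroxy lactone, C5 hydroxyl syn to the lactone carbonyl | O[C@H]1C[C@@H]5[C@]2(C)[C@@H]3[C@@H]([C@H]2C4(OCCO4)C[C@H]3C)[C@@]1(C)C(=O)O5
F4 | step 20 | bridged β-keto lactone | O=C1C[C@@H]5[C@]2(C)[C@@H]3[C@@H]([C@H]2C4(OCCO4)C[C@H]3C)[C@@]1(C)C(=O)O5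
F5 | step 20 | bridged β-hydroxy lactone, C5 hydroxyl anti to the lactone bridge | O[C@@H]1C[C@@H]5[C@]2(C)[C@@H]3[C@@H]([C@H]2C4(OCCO4)C[C@H]3C)[C@@]1(C)C(=O)O5
F6 | step 20 | C5 triethylsilyl ether of F5 | CC[Si](CC)(CC)O[C@@H]1C[C@@H]5[C@]2(C)[C@@H]3[C@@H]([C@H]2C4(OCCO4)C[C@H]3C)[C@@]1(C)C(=O)O5
F7 | step 19 | C5 epimer of 38 | CC[Si](CC)(CC)O[C@H]1C=C[C@]2(C)[C@@H]3[C@@H]([C@H]2C4(OCCO4)C[C@H]3C)[C@@]1(C)CO
F8 | step 19 | C5,C13 allylic diol (both C5 epimers) | OC1C=C[C@]2(C)[C@@H]3[C@@H]([C@H]2C4(OCCO4)C[C@H]3C)[C@@]1(C)CO
F9 | step 19 | β-hydroxy enone (C5 ketone) | O=C1C=C[C@]2(C)[C@@H]3[C@@H]([C@H]2C4(OCCO4)C[C@H]3C)[C@@]1(C)CO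
F10 | step 19 | 1,3-anti diol (C5 hydroxyl on the C8 face) | O[C@@H]1C=C[C@]2(C)[C@@H]3[C@@H]([C@H]2C4(OCCO4)C[C@H]3C)[C@@]1(C)CO
F11 | step 19 | bis(triethylsilyl) ether of F10 | CC[Si](CC)(CC)O[C@@H]1C=C[C@]2(C)[C@@H]3[C@@H]([C@H]2C4(OCCO4)C[C@H]3C)[C@@]1(C)CO[Si](CC)(CC)CC
F12 | step 23 | epoxy diol (C5 and C13 hydroxyls free) | O[C@@H]1[C@H]5O[C@H]5[C@]2(C)[C@@H]3[C@@H]([C@H]2C4(OCCO4)C[C@H]3C)[C@@]1(C)CO
F13 | step 23 | C3,C5,C13 triol | O[C@@H]1C[C@@H](O)[C@]2(C)[C@@H]3[C@@H]([C@H]2C4(OCCO4)C[C@H]3C)[C@@]1(C)CO
F14 | step 23 | O5,O13 acetonide with free C3 hydroxyl | CC1(C)O[C@@H]2C[C@@H](O)[C@]3(C)[C@@H]4[C@@H]([C@H]3C5(OCCO5)C[C@H]4C)[C@@]2(C)CO1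
F15 | step 23 | O5,O13 acetonide with C3 tert-butyldimethylsilyl ether | CC1(C)O[C@@H]2C[C@@H](O[Si](C)(C)C(C)(C)C)[C@]3(C)[C@@H]4[C@@H]([C@H]3C5(OCCO5)C[C@H]4C)[C@@]2(C)CO1
F16 | step 23 | C5,C13 diol with C3 tert-butyldimethylsilyl ether | O[C@@H]1C[C@@H](O[Si](C)(C)C(C)(C)C)[C@]2(C)[C@@H]3[C@@H]([C@H]2C4(OCCO4)C[C@H]3C)[C@@]1(C)CO
F17 | step 7 | deconjugated pyrrolidine amide | O=C(CC(=C)C[C@@H](C)/C=C(\C)CO[Si](c1ccccc1)(c1ccccc1)C(C)(C)C)N1CCCC1
F18 | step 7 | keteniminium triflate | [O-]S(=O)(=O)C(F)(F)F.C(=C=[N+]1CCCC1)C(=C)C[C@@H](C)/C=C(\C)CO[Si](c1ccccc1)(c1ccccc1)C(C)(C)C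
F19 | step 7 | bicyclic cyclobutaniminium triflate | [O-]S(=O)(=O)C(F)(F)F.C1CC[N+](C1)=C2[C@H]3C(=C)C[C@@H](C)[C@@H]2[C@@]3(C)CO[Si](c4ccccc4)(c4ccccc4)C(C)(C)C
F20 | step 14 | homoallylic alcohol, both C3 epimers | CCOC(=O)C[C@@H]1[C@H]2C3(OCCO3)C[C@@H](C)[C@@H]1[C@@]2(C)C(O)CC=C
F21 | step 14 | allyl ketone at C3 | CCOC(=O)C[C@@H]1[C@H]2C3(OCCO3)C[C@@H](C)[C@@H]1[C@@]2(C)C(=O)CC=C
F22 | step 27 | C5 2-[bis(2,2,2-trifluoroethoxy)phosphoryl]propanoate (α-carbon not defined) | CC(C(=O)O[C@@H]1C[C@@H](O[Si](C)(C)C(C)(C)C)[C@]2(C)[C@@H]3[C@@H]([C@H]2C4(OCCO4)C[C@H]3C)[C@@]1(C)COC(C)=O)P(=O)(OCC(F)(F)F)OCC(F)(F)F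
A1 | alternative 1 | cis-fused bicyclo[5.4.0]undecane with C2–C3 epoxide and C11 trimethylsilyl dienol ether | COc1ccc(cc1)CO[C@@H]1C[C@H]6O[C@@]6(C)[C@H]2[C@H](C=CC=C2O[Si](C)(C)C)[C@@]1(C)CO[Si](C)(C)C(C)(C)C
A2 | alternative 1 | tricyclic C9–C10 enone with free C3 hydroxyl | COc5ccc(cc5)CO[C@@H]1C[C@@H](O)[C@]2(C)[C@@H]3[C@@H]([C@H]2C(=O)C=C3)[C@@]1(C)CO[Si](C)(C)C(C)(C)C
A3 | alternative 2 | bicyclo[3.1.1]heptane with 1,3-dithian-2-yl on C2 and C4 chloride | COc1ccc(cc1)CO[C@H](CCl)[C@](C)(CO[Si](C)(C)C(C)(C)C)[C@@H]1[C@H]2C3(OCCO3)C[C@@H](C)[C@@H]1[C@@]2(C)C1SCCCS1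
A4 | alternative 2 | tricyclic C3 dithioketal | COc5ccc(cc5)CO[C@@H]1CC4(SCCCS4)[C@]2(C)[C@@H]3[C@@H]([C@H]2C6(OCCO6)C[C@H]3C)[C@@]1(C)CO[Si](C)(C)C(C)(C)C
A5 | alternative 3 | longibornane-type C11 hydroxy C1 mesylate | COc1ccc(cc1)CO[C@@H]1C[C@@H](O[Si](C)(C)C(C)(C)C)[C@]2(C)[C@@H]3[C@@H]([C@](O)([C@H]2OS(C)(=O)=O)C[C@H]3C)[C@@]1(C)CO[Si](C)(C)C(C)(C)C
A6 | alternative 3 | protected longipinan-11-one core | COc5ccc(cc5)CO[C@@H]1C[C@@H](O[Si](C)(C)C(C)(C)C)[C@]2(C)[C@@H]3[C@@H]([C@H]2C(=O)C[C@H]3C)[C@@]1(C)CO[Si](C)(C)C(C)(C)C
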